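**Plan**
- Retrosynthesis: the eight O-benzyl groups go last. Ring C of the flavanone unit is then cut at C3–C4 and O1–C2 into a ring-A salicylaldehyde and an aryl alkyne that carries the whole flavone unit. The alkyne goes back to an aryl aldehyde, the C5'–C8'' biaryl bond to an 8-iodoflavone and an arylboronate, and the flavone ring to an iodinated acetophenone and an aldehyde.
- Forward order: the flavone unit is built first (iodination, aldol condensation, oxidative ring closure), then the biaryl bond, then the alkyne. The flavanone ring C is closed last, on the complete carbon skeleton.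
- Enabling feature: on ring A the phenol oxygen (future O1) sits ortho to the formyl carbon (future C4). This salicyl pair chelates rhodium for formyl C–H activation, and the same oxygen then closes onto C2.
- Stereochemistry: C2 (S) is the only stereocentre. It is set in the key step by a chiral bifunctional catalyst and afterwards meets only neutral hydrogenolysis.

Key step: step 10

Remark: the biaryl axis carries three ortho oxygen substituents and is taken as freely rotating, so C2 is treated as the only stereo-element.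

**Step 1**
Reactants: 1 1-(2,4,6-trihydroxyphenyl)ethanone
Product: 2 1-[2,4-bis(benzyloxy)-6-hydroxyphenyl]ethanone
Conditions: BnBr (2.1 equiv), K2CO3, DMF, rt
Reagents that add atoms: benzyl bromide, BrCc1ccccc1
Why: Williamson etherification; the phenol hydrogen-bonded to the acetyl carbonyl is the least nucleophilic and should stay free.

**Step 2**
Reactants: 2 1-[2,4-bis(benzyloxy)-6-hydroxyphenyl]ethanone
Product: 3 1-[4,6-bis(benzyloxy)-2-hydroxy-3-iodophenyl]ethanone
Conditions: NIS, TFA (cat.), MeCN, 0 °C to rt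
Reagents that add atoms: N-iodosuccinimide, O=C1CCC(=O)N1I
Why: electrophilic aromatic iodination ortho to the free phenol; C3 (between OH and OBn) is less hindered than C5 (between two OBn groups).

**Step 3**
Reactants: 3 1-[4,6-bis(benzyloxy)-2-hydroxy-3-iodophenyl]ethanone; 4 3,4-bis(benzyloxy)benzaldehyde
Product: 5 (E)-1-[4,6-bis(benzyloxy)-2-hydroxy-3-iodophenyl]-3-[3,4-bis(benzyloxy)phenyl]prop-2-en-1-one
Conditions: KOH (50% aq), EtOH/THF, rt
Reagents that add atoms: none
Why: Claisen–Schmidt aldol condensation with dehydration to the E-enone; aryl iodide and benzyl ethers are inert to hydroxide, and any flavanone formed by early ring closure converges in step 4.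

**Step 4**
Reactants: 5 (E)-1-[4,6-bis(benzyloxy)-2-hydroxy-3-iodophenyl]-3-[3,4-bis(benzyloxy)phenyl]prop-2-en-1-one
Product: 6 5,7-bis(benzyloxy)-2-[3,4-bis(benzyloxy)phenyl]-8-iodo-4H-chromen-4-one
Conditions: I2 (cat.), DMSO, 120 °C
Reagents that add atoms: none
Why: iodine-catalysed oxidative cyclisation of a 2'-hydroxychalcone to a flavone (oxa-Michael closure, α-iodination, loss of HI, DMSO as terminal oxidant); the iodine ortho to the phenol becomes C8.

**Step 5**
Reactants: 7 3-bromo-4,5-dihydroxybenzaldehyde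
Product: 8 3,4-bis(benzyloxy)-5-bromobenzaldehyde
Conditions: BnBr (2.3 equiv), K2CO3, DMF, 60 °C
Reagents that add atoms: benzyl bromide, BrCc1ccccc1
Why: Williamson etherification of both catechol hydroxyls.

**Step 6**
Reactants: 8 3,4-bis(benzyloxy)-5-bromobenzaldehyde
Product: 9 3,4-bis(benzyloxy)-5-(4,4,5,5-tetramethyl-1,3,2-dioxaborolan-2-yl)benzaldehyde
Conditions: B2pin2, PdCl2(dppf) (cat.), KOAc, 1,4-dioxane, 90 °C
Reagents that add atoms: bis(pinacolato)diboron, CC1(C)OB(OC1(C)C)B1OC(C)(C)C(C)(C)O1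
Why: Miyaura borylation of an aryl bromide; the weak base KOAc spares the aldehyde.

**Step 7**
Reactants: 6 5,7-bis(benzyloxy)-2-[3,4-bis(benzyloxy)phenyl]-8-iodo-4H-chromen-4-one; 9 3,4-bis(benzyloxy)-5-(4,4,5,5-tetramethyl-1,3,2-dioxaborolan-2-yl)benzaldehyde
Product: 10 3,4-bis(benzyloxy)-5-{5,7-bis(benzyloxy)-2-[3,4-bis(benzyloxy)phenyl]-4-oxo-4H-chromen-8-yl}benzaldehyde
Conditions: Pd(OAc)2 (5 mol %), SPhos (10 mol %), K3PO4, toluene/H2O, 90 °C
Reagents that add atoms: none
Why: Suzuki–Miyaura coupling; the bulky dialkylbiarylphosphine SPhos is suited to the C8 iodide flanked by two oxygen substituents, and aldehyde and flavone tolerate the conditions.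

**Step 8**
Reactants: 10 3,4-bis(benzyloxy)-5-{5,7-bis(benzyloxy)-2-[3,4-bis(benzyloxy)phenyl]-4-oxo-4H-chromen-8-yl}benzaldehyde
Product: 11 5,7-bis(benzyloxy)-2-[3,4-bis(benzyloxy)phenyl]-8-[2,3-bis(benzyloxy)-5-ethynylphenyl]-4H-chromen-4-one
Conditions: dimethyl (1-diazo-2-oxopropyl)phosphonate, K2CO3, MeOH/THF, 0 °C to rt
Reagents that add atoms: dimethyl (1-diazo-2-oxopropyl)phosphonate, CC(=O)C(=[N+]=[N-])P(=O)(OC)OC
Why: Seyferth–Gilbert homologation in the Ohira–Bestmann variant turns the aryl aldehyde into the terminal alkyne under mild carbonate/methanol conditions that the flavone and benzyl ethers tolerate.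

**Step 9**
Reactants: 12 2,4,6-trihydroxybenzaldehyde
Product: 13 2,4-bis(benzyloxy)-6-hydroxybenzaldehyde
Conditions: BnBr (2.0 equiv), K2CO3, DMF, rt
Reagents that add atoms: benzyl bromide, BrCc1ccccc1
Why: Williamson etherification; the phenol chelated to the formyl group should stay free, and it is the handle the key step needs.

**Step 10**
Reactants: 13 2,4-bis(benzyloxy)-6-hydroxybenzaldehyde; 11 5,7-bis(benzyloxy)-2-[3,4-bis(benzyloxy)phenyl]-8-[2,3-bis(benzyloxy)-5-ethynylphenyl]-4H-chromen-4-one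
Product: 15 (2S)-5,7-bis(benzyloxy)-2-(3,4-bis(benzyloxy)-5-{5,7-bis(benzyloxy)-2-[3,4-bis(benzyloxy)phenyl]-4-oxo-4H-chromen-8-yl}phenyl)chroman-4-one, via (E)-2'-hydroxychalcone 14 (not isolated)
Conditions: [RhCl(cod)]2 (2.5 mol %), dppf (5 mol %), Na2CO3 (10 mol %), toluene, 80 °C; then 0 °C, 1-[3,5-bis(trifluoromethyl)phenyl]-3-(6'-methoxycinchonan-9-yl)thiourea (20 mol %, the appropriate pseudoenantiomer of the 9-epi series)
Reagents that add atoms: none
Why: The free phenol of 13 binds rhodium as a phenoxide and directs insertion into the adjacent formyl C–H bond to give a five-membered acyl(hydrido)rhodacycle; syn-hydrometalation of the terminal alkyne of 11 and acyl–vinyl reductive elimination give the (E)-2'-hydroxychalcone 14, and the same phenol oxygen then adds to the enone β-carbon. The closest known reaction type is the tandem rhodium-catalysed alkyne hydroacylation/oxa-Michael synthesis of chroman-4-ones from salicylaldehydes, run here with the bifunctional cinchona-thiourea catalysis known for the cyclisation of 2'-hydroxychalcones to flavanones. Ring C of the flavanone closes by a 6-endo-trig oxa-Michael addition. The C2 stereocentre is set under kinetic control by the catalyst, whose thiourea binds the enone carbonyl while the quinuclidine nitrogen guides the phenol to one enone face (the quinidine-derived catalyst or its quinine-derived pseudoenantiomer is taken according to which gives the 2S sense in a trial on a model chalcone). The step needs linear regiochemistry, which the aryl group should secure by sending rhodium to the unhindered alkyne terminus, and it needs the racemic background closure and the retro-Michael opening to stay slow, which the small amount of insoluble carbonate, the low temperature of the second stage and the 4'-O-benzyl group on ring B (no quinone-methide opening) should secure.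

**Step 11**
Reactants: 15 (2S)-5,7-bis(benzyloxy)-2-(3,4-bis(benzyloxy)-5-{5,7-bis(benzyloxy)-2-[3,4-bis(benzyloxy)phenyl]-4-oxo-4H-chromen-8-yl}phenyl)chroman-4-one
Product: 16 (2S)-2-{3,4-dihydroxy-5-[2-(3,4-dihydroxyphenyl)-5,7-dihydroxy-4-oxo-4H-chromen-8-yl]phenyl}-5,7-dihydroxychroman-4-one
Conditions: H2 (1 atm), 10% Pd/C, THF/MeOH, rt
Reagents that add atoms: none
Why: catalytic hydrogenolysis of the eight aryl benzyl ethers under neutral conditions, which avoids base-mediated ring opening and racemisation at C2; at 1 atm and rt the flavone double bond and the flavanone C2–O1 bond should survive if the reaction is stopped at completion.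

**Compound list**
1 | 1-(2,4,6-trihydroxyphenyl)ethanone | CC(=O)c1c(O)cc(O)cc1O | starting material
2 | 1-[2,4-bis(benzyloxy)-6-hydroxyphenyl]ethanone | CC(=O)c1c(O)cc(OCc2ccccc2)cc1OCc1ccccc1 | intermediate
3 | 1-[4,6-bis(benzyloxy)-2-hydroxy-3-iodophenyl]ethanone | CC(=O)c1c(O)c(I)c(OCc2ccccc2)cc1OCc1ccccc1 | intermediate
4 | 3,4-bis(benzyloxy)benzaldehyde | O=Cc1ccc(OCc2ccccc2)c(OCc2ccccc2)c1 | starting material
5 | (E)-1-[4,6-bis(benzyloxy)-2-hydroxy-3-iodophenyl]-3-[3,4-bis(benzyloxy)phenyl]prop-2-en-1-one | O=C(/C=C/c1ccc(OCc2ccccc2)c(OCc2ccccc2)c1)c1c(O)c(I)c(OCc2ccccc2)cc1OCc1ccccc1 | intermediate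
6 | 5,7-bis(benzyloxy)-2-[3,4-bis(benzyloxy)phenyl]-8-iodo-4H-chromen-4-one | O=c1cc(-c2ccc(OCc3ccccc3)c(OCc3ccccc3)c2)oc2c(I)c(OCc3ccccc3)cc(OCc3ccccc3)c12 | intermediate
7 | 3-bromo-4,5-dihydroxybenzaldehyde | O=Cc1cc(O)c(O)c(Br)c1 | starting material
8 | 3,4-bis(benzyloxy)-5-bromobenzaldehyde | O=Cc1cc(Br)c(OCc2ccccc2)c(OCc2ccccc2)c1 | intermediate
9 | 3,4-bis(benzyloxy)-5-(4,4,5,5-tetramethyl-1,3,2-dioxaborolan-2-yl)benzaldehyde | O=Cc1cc(OCc2ccccc2)c(OCc2ccccc2)c(B2OC(C)(C)C(C)(C)O2)c1 | intermediate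
10 | 3,4-bis(benzyloxy)-5-{5,7-bis(benzyloxy)-2-[3,4-bis(benzyloxy)phenyl]-4-oxo-4H-chromen-8-yl}benzaldehyde | O=Cc1cc(OCc2ccccc2)c(OCc2ccccc2)c(-c2c(OCc3ccccc3)cc(OCc3ccccc3)c3c(=O)cc(-c4ccc(OCc5ccccc5)c(OCc5ccccc5)c4)oc23)c1 | intermediate
11 | 5,7-bis(benzyloxy)-2-[3,4-bis(benzyloxy)phenyl]-8-[2,3-bis(benzyloxy)-5-ethynylphenyl]-4H-chromen-4-one | C#Cc1cc(OCc2ccccc2)c(OCc2ccccc2)c(-c2c(OCc3ccccc3)cc(OCc3ccccc3)c3c(=O)cc(-c4ccc(OCc5ccccc5)c(OCc5ccccc5)c4)oc23)c1 | intermediate
12 | 2,4,6-trihydroxybenzaldehyde | O=Cc1c(O)cc(O)cc1O | starting material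
13 | 2,4-bis(benzyloxy)-6-hydroxybenzaldehyde | O=Cc1c(O)cc(OCc2ccccc2)cc1OCc1ccccc1 | intermediate
14 | (E)-1-[2,4-bis(benzyloxy)-6-hydroxyphenyl]-3-(3,4-bis(benzyloxy)-5-{5,7-bis(benzyloxy)-2-[3,4-bis(benzyloxy)phenyl]-4-oxo-4H-chromen-8-yl}phenyl)prop-2-en-1-one | O=C(/C=C/c1cc(OCc2ccccc2)c(OCc2ccccc2)c(-c2c(OCc3ccccc3)cc(OCc3ccccc3)c3c(=O)cc(-c4ccc(OCc5ccccc5)c(OCc5ccccc5)c4)oc23)c1)c1c(O)cc(OCc2ccccc2)cc1OCc1ccccc1 | intermediate
15 | (2S)-5,7-bis(benzyloxy)-2-(3,4-bis(benzyloxy)-5-{5,7-bis(benzyloxy)-2-[3,4-bis(benzyloxy)phenyl]-4-oxo-4H-chromen-8-yl}phenyl)chroman-4-one | O=C1C[C@@H](c2cc(OCc3ccccc3)c(OCc3ccccc3)c(-c3c(OCc4ccccc4)cc(OCc4ccccc4)c4c(=O)cc(-c5ccc(OCc6ccccc6)c(OCc6ccccc6)c5)oc34)c2)Oc2cc(OCc3ccccc3)cc(OCc3ccccc3)c21 | intermediate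
16 | (2S)-2-{3,4-dihydroxy-5-[2-(3,4-dihydroxyphenyl)-5,7-dihydroxy-4-oxo-4H-chromen-8-yl]phenyl}-5,7-dihydroxychroman-4-one | O=C1C[C@@H](c2cc(O)c(O)c(-c3c(O)cc(O)c4c(=O)cc(-c5ccc(O)c(O)c5)oc34)c2)Oc2cc(O)cc(O)c21 | target

**Step count**
Total steps: 11. Longest linear sequence: 8 steps (steps 1, 2, 3, 4, 7, 8, 10, 11).

**Steps most likely to fail**

Step 10. The alkyne may insert with the wrong regiochemistry or oligomerise at rhodium, and a racemic background ring closure or a reversible retro-Michael opening may erode the enantiomeric purity. Fallback, setting out from aldehyde 10 and acetophenone 2: Claisen–Schmidt condensation (KOH, EtOH/THF) would give chalcone 14 as an isolated compound. Heating 14 with NaOAc in EtOH would close it to the racemic flavanone F1. Preparative HPLC on a chiral stationary phase would separate 15 from the (2R)-enantiomer F2, which is re-equilibrated through 14 with NaOAc and recycled. The route is rejoined at 15.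

Step 7. Transmetalation at the doubly ortho-flanked C8 position may be slow, so that protodeboronation of the boronate and hydrodeiodination of the iodide take over. Fallback, setting out from bromide 8: acetalisation (ethylene glycol, TsOH, toluene, reflux) would give the dioxolane-protected bromide F3. Bromine–lithium exchange (n-BuLi, THF, −78 °C) would give the aryllithium F4, and ZnCl2 would turn it into the arylzinc chloride F5. Negishi coupling of F5 with iodide 6 (Pd2(dba)3, RuPhos, THF, 60 °C) would give the biaryl acetal F6. Aqueous HCl in THF would release the aldehyde, and the route is rejoined at 10.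

Step 11. The flavone double bond may be over-reduced, the benzylic C2–O1 bond of the flavanone may be opened by hydrogenolysis, or the reaction may stall because partly debenzylated intermediates are poorly soluble. Fallback, setting out from 15: non-reductive Lewis-acid debenzylation with BCl3 and pentamethylbenzene as cation scavenger (CH2Cl2, −78 °C) would give 16 directly, without hydrogen or palladium.

**Further compounds**
F1 | step 10 | racemic 5,7-bis(benzyloxy)-2-(3,4-bis(benzyloxy)-5-{5,7-bis(benzyloxy)-2-[3,4-bis(benzyloxy)phenyl]-4-oxo-4H-chromen-8-yl}phenyl)chroman-4-one | O=C1CC(c2cc(OCc3ccccc3)c(OCc3ccccc3)c(-c3c(OCc4ccccc4)cc(OCc4ccccc4)c4c(=O)cc(-c5ccc(OCc6ccccc6)c(OCc6ccccc6)c5)oc34)c2)Oc2cc(OCc3ccccc3)cc(OCc3ccccc3)c21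
F2 | step 10 | (2R)-5,7-bis(benzyloxy)-2-(3,4-bis(benzyloxy)-5-{5,7-bis(benzyloxy)-2-[3,4-bis(benzyloxy)phenyl]-4-oxo-4H-chromen-8-yl}phenyl)chroman-4-one | O=C1C[C@H](c2cc(OCc3ccccc3)c(OCc3ccccc3)c(-c3c(OCc4ccccc4)cc(OCc4ccccc4)c4c(=O)cc(-c5ccc(OCc6ccccc6)c(OCc6ccccc6)c5)oc34)c2)Oc2cc(OCc3ccccc3)cc(OCc3ccccc3)c21
F3 | step 7 | 2-[3,4-bis(benzyloxy)-5-bromophenyl]-1,3-dioxolane | C1COC(O1)c1cc(Br)c(OCc2ccccc2)c(OCc2ccccc2)c1
F4 | step 7 | [2,3-bis(benzyloxy)-5-(1,3-dioxolan-2-yl)phenyl]lithium | C1COC(O1)c1cc([Li])c(OCc2ccccc2)c(OCc2ccccc2)c1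
F5 | step 7 | [2,3-bis(benzyloxy)-5-(1,3-dioxolan-2-yl)phenyl]zinc chloride | C1COC(O1)c1cc([Zn]Cl)c(OCc2ccccc2)c(OCc2ccccc2)c1
F6 | step 7 | 5,7-bis(benzyloxy)-2-[3,4-bis(benzyloxy)phenyl]-8-[2,3-bis(benzyloxy)-5-(1,3-dioxolan-2-yl)phenyl]-4H-chromen-4-one | C1COC(O1)c1cc(OCc2ccccc2)c(OCc2ccccc2)c(-c2c(OCc3ccccc3)cc(OCc3ccccc3)c3c(=O)cc(-c4ccc(OCc5ccccc5)c(OCc5ccccc5)c4)oc23)c1
F0 | step 11 | none | none
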